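## Retrosynthetic overview

- The (12Z)-diene is made last: C13–C14 by Stille vinylation of a (Z)-vinyl iodide, which comes from a C12 aldehyde by iodo-Wittig olefination.
- Rings A and B are closed in one light-driven radical bicyclisation of an acyclic tertiary α-bromo ester diene: ring A first (C4–C5), then ring B (C9–C10), ending in the exocyclic C8=C17 alkene.
- The only stereocentre in that acyclic precursor is the C6 acetoxy carbon; it is meant to direct C4, C5, C9 and C10 during the bicyclisation.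
- The precursor is assembled linearly: C3=C4 (Wittig), C1–C2 with (E)-C5=C10 (Johnson–Claisen), C9–C11 (Negishi), (E)-C8=C9 (carboalumination–iodination), C5–C10 (Grignard).
- C6 is bought in methyl (S)-glycidate, which is opened at C7 by acetylide.

Assumption: atom positions are cited in labdane numbering (C1–C20), and methyl (2S)-glycidate is taken as a purchasable single-enantiomer building block.

## Route

Step 1
Reactants: 1 methyl (2S)-oxirane-2-carboxylate; 2 acetylene
Product: 3 methyl (2S)-2-hydroxypent-4-ynoate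
Conditions: HC≡CH, n-BuLi, THF, −78 °C; BF3·OEt2; then 1, −78 °C; aq. NH4Cl
Reagents that add atoms: acetylene (2), C#C
Why: Yamaguchi–Hirao alkynylation, in which the BF3-activated epoxide is opened by SN2 attack at the unsubstituted C3 while the ester is inert at −78 °C, so the purchased stereocentre (future C6) is not touched.

Step 2
Reactants: 3 methyl (2S)-2-hydroxypent-4-ynoate; 4 tert-butyl(chloro)dimethylsilane
Product: 5 methyl (2S)-2-[(tert-butyldimethylsilyl)oxy]pent-4-ynoate
Conditions: t-BuMe2SiCl, imidazole, DMF, 25 °C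
Reagents that add atoms: tert-butyl(chloro)dimethylsilane (4), CC(C)(C)[Si](C)(C)Cl
Why: Standard silyl ether formation, protecting the future C6 hydroxyl for the hydride, Grignard, aluminium and Claisen steps without touching the stereocentre.

Step 3
Reactants: 5 methyl (2S)-2-[(tert-butyldimethylsilyl)oxy]pent-4-ynoate; 6 isopropenylmagnesium bromide
Product: 8 (3RS,4S)-4-[(tert-butyldimethylsilyl)oxy]-2-methylhept-1-en-6-yn-3-ol, via aldehyde 7 (not isolated)
Conditions: i-Bu2AlH (1.1 equiv), CH2Cl2, −78 °C; then CH2=C(Me)MgBr (3 equiv), THF, −78 → 0 °C; aq. KNaC4H4O6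
Reagents that add atoms: isopropenylmagnesium bromide (6), CC(=C)[Mg]Br
Why: Low-temperature half-reduction gives an aluminium hemiacetal that releases the α-silyloxy aldehyde only as the Grignard reagent consumes it, so C6 is not epimerised; the new carbinol (future C5) forms as a mixture that is erased in step 5.

Step 4
Reactants: 8 (3RS,4S)-4-[(tert-butyldimethylsilyl)oxy]-2-methylhept-1-en-6-yn-3-ol; 9 trimethylaluminium; 10 iodine
Product: 12 (3RS,4S,6E)-4-[(tert-butyldimethylsilyl)oxy]-7-iodo-2,6-dimethylhepta-1,6-dien-3-ol, via alkenylalane 11 (not isolated)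
Conditions: Me3Al (4 equiv), Cp2ZrCl2 (0.3 equiv), CH2Cl2, 0 → 25 °C; then I2, THF, −30 °C; aq. Na2S2O3/NaHCO3
Reagents that add atoms: trimethylaluminium (9), C[Al](C)C; iodine (10), [I][I]
Why: Negishi zirconium-catalysed carboalumination adds methyl and aluminium syn across the terminal alkyne (methyl on the internal carbon), and iodinolysis with retention fixes the (E)-geometry of the future C8=C9 alkene.

Step 5
Reactants: 12 (3RS,4S,6E)-4-[(tert-butyldimethylsilyl)oxy]-7-iodo-2,6-dimethylhepta-1,6-dien-3-ol; 13 triethyl orthoacetate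
Product: 14 ethyl (4E,6S,8E)-6-[(tert-butyldimethylsilyl)oxy]-9-iodo-4,8-dimethylnona-4,8-dienoate
Conditions: MeC(OEt)3 (6 equiv), EtCO2H (0.1 equiv), xylenes, 140 °C, EtOH distilled off
Reagents that add atoms: triethyl orthoacetate (13), CC(OCC)(OCC)OCC
Why: Johnson–Claisen rearrangement through a chair transition state with the C6-bearing substituent equatorial gives the (E)-trisubstituted C5=C10 alkene and adds C1–C3; both C5 epimers converge and C6 is untouched.

Step 6
Reactants: 14 ethyl (4E,6S,8E)-6-[(tert-butyldimethylsilyl)oxy]-9-iodo-4,8-dimethylnona-4,8-dienoate; 15 (1,3-dioxolan-2-ylmethyl)zinc bromide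
Product: 16 ethyl (4E,6S,8E)-6-[(tert-butyldimethylsilyl)oxy]-10-(1,3-dioxolan-2-yl)-4,8-dimethyldeca-4,8-dienoate
Conditions: 15 (1.5 equiv), PdCl2(dppf) (5 mol%), THF, 50 °C
Reagents that add atoms: (1,3-dioxolan-2-ylmethyl)zinc bromide (15), Br[Zn]CC1OCCO1
Why: Negishi sp2–sp3 cross-coupling proceeds with retention of alkene geometry and installs C11 and C12 (as a masked aldehyde), with the ester and silyl ether tolerated by the organozinc.

Step 7
Reactants: 16 ethyl (4E,6S,8E)-6-[(tert-butyldimethylsilyl)oxy]-10-(1,3-dioxolan-2-yl)-4,8-dimethyldeca-4,8-dienoate; 17 methyl 2-(triphenyl-λ5-phosphanylidene)propanoate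
Product: 19 methyl (2E,6E,8S,10E)-8-[(tert-butyldimethylsilyl)oxy]-12-(1,3-dioxolan-2-yl)-2,6,10-trimethyldodeca-2,6,10-trienoate, via aldehyde 18 (not isolated)
Conditions: i-Bu2AlH (1.05 equiv), CH2Cl2, −78 °C; then MeOH (1 equiv), 17 (1.5 equiv), −78 → 25 °C
Reagents that add atoms: methyl 2-(triphenyl-λ5-phosphanylidene)propanoate (17), COC(=O)C(C)=P(c1ccccc1)(c1ccccc1)c1ccccc1
Why: Half-reduction of the ethyl ester followed by Wittig olefination with the stabilised ylide in the same flask gives the (E)-2-methyl enoate that carries C4, C18 and C19.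

Step 8
Reactants: 19 methyl (2E,6E,8S,10E)-8-[(tert-butyldimethylsilyl)oxy]-12-(1,3-dioxolan-2-yl)-2,6,10-trimethyldodeca-2,6,10-trienoate; 20 acetic anhydride
Product: 22 methyl (2E,6E,8S,10E)-8-acetoxy-12-(1,3-dioxolan-2-yl)-2,6,10-trimethyldodeca-2,6,10-trienoate, via alcohol 21 (not isolated)
Conditions: Bu4NF (1.2 equiv), THF, 0 → 25 °C; then Et3N, 4-(dimethylamino)pyridine (cat.), Ac2O (3 equiv)
Reagents that add atoms: acetic anhydride (20), CC(=O)OC(C)=O
Why: Fluoride desilylation and in-flask acylation install the final C6 acetate on the unhindered acyclic alcohol, once all hydride and Grignard steps are past, without touching the stereocentre.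

Step 9
Reactants: 22 methyl (2E,6E,8S,10E)-8-acetoxy-12-(1,3-dioxolan-2-yl)-2,6,10-trimethyldodeca-2,6,10-trienoate; 23 dimethyl(phenyl)silane; 24 N-bromosuccinimide
Product: 26 methyl (2RS,6E,8S,10E)-8-acetoxy-2-bromo-12-(1,3-dioxolan-2-yl)-2,6,10-trimethyldodeca-6,10-dienoate, via silyl ketene acetal 25 (not isolated)
Conditions: Cu(OAc)2 (5 mol%), 1,2-bis(diphenylphosphino)benzene (5 mol%), PhMe2SiH (1.5 equiv), toluene, 25 °C; then THF, −78 °C, NBS (1.3 equiv)
Reagents that add atoms: N-bromosuccinimide (24), O=C1CCC(=O)N1Br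
Why: Copper hydride-catalysed conjugate hydrosilylation is selective for the enoate over the isolated trisubstituted alkenes and gives a silyl ketene acetal that NBS brominates at the α-carbon; the C4 epimers converge in step 10.

Step 10
Reactants: 26 methyl (2RS,6E,8S,10E)-8-acetoxy-2-bromo-12-(1,3-dioxolan-2-yl)-2,6,10-trimethyldodeca-6,10-dienoate
Product: 27 methyl (4S,5R,6S,9S,10R)-6-acetoxy-12,12-(ethylenedioxy)-13,14,15,16-tetranorlabd-8(17)-en-19-oate
Conditions: fac-Ir(ppy)3 (1 mol%), Co(dmgH)2(py)Cl (2 mol%), K2HPO4 (2 equiv), MeCN (0.005 M), 450 nm LEDs, 25 °C, Ar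
Reagents that add atoms: none
Why: Proposed new method: a visible-light dehydrobrominative radical polyene bicyclisation under dual iridium/cobaloxime catalysis, in which photoexcited fac-Ir(ppy)3 reduces the tertiary α-bromo ester to the electrophilic C4 radical, this radical closes ring A by 6-endo attack on C5 (the C6–H eclipses the C5=C10 bond to avoid A(1,3) strain with the C20 methyl and the radical adds anti to the C6–C7 bond with the acetoxy group outside, so C6 fixes C5 and ends equatorial), the tertiary C10 radical closes ring B through a chair onto C9 of the (E)-C8=C9 alkene (trans fusion, C9 side chain equatorial), and divalent cobalt removes a hydrogen atom from the C17 methyl of the tertiary C8 radical to give the exocyclic alkene while the cobalt hydride is deprotonated and reoxidised by tetravalent iridium (net loss of HBr, taken up by K2HPO4); the ester is expected axial at C4 by analogy with manganese triacetate cyclisations of 2-methyl-3-oxo esters, and the closest known reaction types are the Mn(OAc)3/Cu(OAc)2 oxidative polyene cyclisation of β-keto esters, cobaloxime-catalysed visible-light alkyl Heck-type cyclisations of alkyl halides and photoredox/cobaloxime desaturations, none of which has been shown for a simple α-bromo ester polyene, for control by an allylic acyloxy stereocentre, or for a 6-endo/6-endo cascade ended by exocyclic dehydrogenation.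

Step 11
Reactants: 27 methyl (4S,5R,6S,9S,10R)-6-acetoxy-12,12-(ethylenedioxy)-13,14,15,16-tetranorlabd-8(17)-en-19-oate; 28 water
Product: 29 methyl (4S,5R,6S,9S,10R)-6-acetoxy-12-oxo-13,14,15,16-tetranorlabd-8(17)-en-19-oate
Conditions: 1 M aq. HCl/THF (1:4), 25 °C
Reagents that add atoms: water (28), O
Why: Acid-catalysed acetal hydrolysis in dilute acid at room temperature leaves the acetate, the hindered methyl ester and the exocyclic alkene alone, and no stereocentre is α to the new aldehyde.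

Step 12
Reactants: 29 methyl (4S,5R,6S,9S,10R)-6-acetoxy-12-oxo-13,14,15,16-tetranorlabd-8(17)-en-19-oate; 30 ethyltriphenylphosphonium iodide; 10 iodine
Product: 31 methyl (4S,5R,6S,9S,10R,12Z)-6-acetoxy-13-iodo-14,15-dinorlabda-8(17),12-dien-19-oate
Conditions: 30 (2 equiv), n-BuLi, THF, 25 °C; I2, −78 °C; NaN(SiMe3)2, −20 °C; then 29, −78 → −20 °C
Reagents that add atoms: ethyltriphenylphosphonium iodide (30), CC[P+](c1ccccc1)(c1ccccc1)c1ccccc1.[I-]; iodine (10), [I][I]
Why: Stork–Zhao-type Wittig olefination with the α-iodo ylide gives the (Z)-2-iodoalk-2-ene (iodine cis to C11) under kinetic control at low temperature, where the ylide reacts with the aldehyde much faster than with the esters.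

Step 13
Reactants: 31 methyl (4S,5R,6S,9S,10R,12Z)-6-acetoxy-13-iodo-14,15-dinorlabda-8(17),12-dien-19-oate; 32 tributyl(vinyl)stannane
Product: 33 methyl (4S,5R,6S,9S,10R,12Z)-6-acetoxylabda-8(17),12,14-trien-19-oate
Conditions: 32 (1.5 equiv), PdCl2(MeCN)2 (5 mol%), DMF, 25 °C, dark
Reagents that add atoms: tributyl(vinyl)stannane (32), CCCC[Sn](CCCC)(CCCC)C=C
Why: Stille coupling replaces iodine by vinyl with retention of alkene geometry under neutral conditions, completing the (12Z)-diene without risk to the acetate or the skipped exocyclic alkene.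

## Compound list

1 | methyl (2S)-oxirane-2-carboxylate (methyl (S)-glycidate) | COC(=O)[C@@H]1CO1 | starting material
2 | acetylene | C#C | starting material
3 | methyl (2S)-2-hydroxypent-4-ynoate | C#CC[C@H](O)C(=O)OC | intermediate
4 | tert-butyl(chloro)dimethylsilane | CC(C)(C)[Si](C)(C)Cl | starting material
5 | methyl (2S)-2-[(tert-butyldimethylsilyl)oxy]pent-4-ynoate | C#CC[C@H](O[Si](C)(C)C(C)(C)C)C(=O)OC | intermediate
6 | isopropenylmagnesium bromide | CC(=C)[Mg]Br | starting material
7 | (2S)-2-[(tert-butyldimethylsilyl)oxy]pent-4-ynal, formed in the flask | C#CC[C@H](O[Si](C)(C)C(C)(C)C)C=O | intermediate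
8 | (3RS,4S)-4-[(tert-butyldimethylsilyl)oxy]-2-methylhept-1-en-6-yn-3-ol | C#CC[C@H](O[Si](C)(C)C(C)(C)C)C(O)C(C)=C | intermediate
9 | trimethylaluminium | C[Al](C)C | starting material
10 | iodine | [I][I] | starting material
11 | alkenylalane: [(1E,4S,5RS)-4-[(tert-butyldimethylsilyl)oxy]-5-[(dimethylalumanyl)oxy]-2,6-dimethylhepta-1,6-dien-1-yl]dimethylalumane, formed in the flask | C[Al](C)/C=C(\C)C[C@H](O[Si](C)(C)C(C)(C)C)C(O[Al](C)C)C(C)=C | intermediate
12 | (3RS,4S,6E)-4-[(tert-butyldimethylsilyl)oxy]-7-iodo-2,6-dimethylhepta-1,6-dien-3-ol | I/C=C(\C)C[C@H](O[Si](C)(C)C(C)(C)C)C(O)C(C)=C | intermediate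
13 | triethyl orthoacetate | CC(OCC)(OCC)OCC | starting material
14 | ethyl (4E,6S,8E)-6-[(tert-butyldimethylsilyl)oxy]-9-iodo-4,8-dimethylnona-4,8-dienoate | I/C=C(\C)C[C@H](O[Si](C)(C)C(C)(C)C)/C=C(\C)CCC(=O)OCC | intermediate
15 | (1,3-dioxolan-2-ylmethyl)zinc bromide | Br[Zn]CC1OCCO1 | starting material
16 | ethyl (4E,6S,8E)-6-[(tert-butyldimethylsilyl)oxy]-10-(1,3-dioxolan-2-yl)-4,8-dimethyldeca-4,8-dienoate | O1CCOC1C/C=C(\C)C[C@H](O[Si](C)(C)C(C)(C)C)/C=C(\C)CCC(=O)OCC | intermediate
17 | methyl 2-(triphenyl-λ5-phosphanylidene)propanoate | COC(=O)C(C)=P(c1ccccc1)(c1ccccc1)c1ccccc1 | starting material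
18 | (4E,6S,8E)-6-[(tert-butyldimethylsilyl)oxy]-10-(1,3-dioxolan-2-yl)-4,8-dimethyldeca-4,8-dienal, formed in the flask | O1CCOC1C/C=C(\C)C[C@H](O[Si](C)(C)C(C)(C)C)/C=C(\C)CCC=O | intermediate
19 | methyl (2E,6E,8S,10E)-8-[(tert-butyldimethylsilyl)oxy]-12-(1,3-dioxolan-2-yl)-2,6,10-trimethyldodeca-2,6,10-trienoate | O1CCOC1C/C=C(\C)C[C@H](O[Si](C)(C)C(C)(C)C)/C=C(\C)CC/C=C(\C)C(=O)OC | intermediate
20 | acetic anhydride | CC(=O)OC(C)=O | starting material
21 | methyl (2E,6E,8S,10E)-12-(1,3-dioxolan-2-yl)-8-hydroxy-2,6,10-trimethyldodeca-2,6,10-trienoate, formed in the flask | O1CCOC1C/C=C(\C)C[C@H](O)/C=C(\C)CC/C=C(\C)C(=O)OC | intermediate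
22 | methyl (2E,6E,8S,10E)-8-acetoxy-12-(1,3-dioxolan-2-yl)-2,6,10-trimethyldodeca-2,6,10-trienoate | O1CCOC1C/C=C(\C)C[C@H](OC(C)=O)/C=C(\C)CC/C=C(\C)C(=O)OC | intermediate
23 | dimethyl(phenyl)silane | C[SiH](C)c1ccccc1 | starting material
24 | N-bromosuccinimide | O=C1CCC(=O)N1Br | starting material
25 | silyl ketene acetal: (6E,8S,10E)-8-acetoxy-1-[dimethyl(phenyl)silyloxy]-12-(1,3-dioxolan-2-yl)-1-methoxy-2,6,10-trimethyldodeca-1,6,10-triene, formed in the flask | O1CCOC1C/C=C(\C)C[C@H](OC(C)=O)/C=C(\C)CCCC(C)=C(OC)O[Si](C)(C)c1ccccc1 | intermediate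
26 | methyl (2RS,6E,8S,10E)-8-acetoxy-2-bromo-12-(1,3-dioxolan-2-yl)-2,6,10-trimethyldodeca-6,10-dienoate | O1CCOC1C/C=C(\C)C[C@H](OC(C)=O)/C=C(\C)CCCC(C)(Br)C(=O)OC | intermediate
27 | methyl (4S,5R,6S,9S,10R)-6-acetoxy-12,12-(ethylenedioxy)-13,14,15,16-tetranorlabd-8(17)-en-19-oate (trans-decalin; 4β-CO2Me axial, 5α-H, 6α-OAc equatorial, 8-methylidene, 9β-CH2-dioxolanyl, 10β-Me) | O3CCOC3C[C@H]1C(=C)C[C@H](OC(C)=O)[C@@H]2[C@]1(C)CCC[C@]2(C)C(=O)OC | intermediate
28 | water | O | starting material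
29 | methyl (4S,5R,6S,9S,10R)-6-acetoxy-12-oxo-13,14,15,16-tetranorlabd-8(17)-en-19-oate (C9 carries CH2CHO) | O=CC[C@H]1C(=C)C[C@H](OC(C)=O)[C@@H]2[C@]1(C)CCC[C@]2(C)C(=O)OC | intermediate
30 | ethyltriphenylphosphonium iodide | CC[P+](c1ccccc1)(c1ccccc1)c1ccccc1.[I-] | starting material
31 | methyl (4S,5R,6S,9S,10R,12Z)-6-acetoxy-13-iodo-14,15-dinorlabda-8(17),12-dien-19-oate (C9 carries (2Z)-3-iodobut-2-enyl) | I/C(C)=C\C[C@H]1C(=C)C[C@H](OC(C)=O)[C@@H]2[C@]1(C)CCC[C@]2(C)C(=O)OC | intermediate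
32 | tributyl(vinyl)stannane | CCCC[Sn](CCCC)(CCCC)C=C | starting material
33 | methyl (4S,5R,6S,9S,10R,12Z)-6-acetoxylabda-8(17),12,14-trien-19-oate (methyl 6α-acetoxy-cis-communate) | C=C/C(C)=C\C[C@H]1C(=C)C[C@H](OC(C)=O)[C@@H]2[C@]1(C)CCC[C@]2(C)C(=O)OC | target

## Step count

Total step count: 13.
Longest linear sequence: 13 steps (1 → 33); all other inputs are purchased reagents.

## Steps most likely to fail

**Step 10, the proposed photochemical bicyclisation.** This is the least certain step. The failure modes are: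
- attack on the other face of C5=C10 (anti to the acetoxy group), which would give the decalin of opposite absolute sense with an axial 6-acetate;
- the C4 epimer with an equatorial ester;
- hydrogen abstraction by cobalt from the C4 or C10 radical before ring closure;
- endocyclic instead of exocyclic termination.

The fallback uses known chemistry, sets out from ester 16 and comes back to the route at 27. Claisen condensation of 16 with the lithium enolate of methyl propanoate (LiN(i-Pr)2, THF, −78 → 0 °C) gives methyl (2RS,6E,8S,10E)-8-[(tert-butyldimethylsilyl)oxy]-12-(1,3-dioxolan-2-yl)-2,6,10-trimethyl-3-oxododeca-6,10-dienoate F1. Oxidative free-radical bicyclisation with Mn(OAc)3·2H2O and Cu(OAc)2·H2O in degassed EtOH then gives methyl (4R,5R,6S,9S,10R)-6-[(tert-butyldimethylsilyl)oxy]-12,12-(ethylenedioxy)-3-oxo-13,14,15,16-tetranorlabd-8(17)-en-19-oate F2; here trivalent manganese makes the keto ester radical and divalent copper turns the last tertiary radical into the exocyclic alkene, a sequence with established axial-ester and trans-decalin selectivity. Condensation with TsNHNH2 (EtOH, 70 °C) gives the 3-(4-methylbenzenesulfonyl)hydrazone of that ketone F3. Catecholborane followed by NaOAc·3H2O removes the C3 oxygen to give methyl (4S,5R,6S,9S,10R)-6-[(tert-butyldimethylsilyl)oxy]-12,12-(ethylenedioxy)-13,14,15,16-tetranorlabd-8(17)-en-19-oate F4. Bu4NF (THF, 50 °C) frees methyl (4S,5R,6S,9S,10R)-12,12-(ethylenedioxy)-6-hydroxy-13,14,15,16-tetranorlabd-8(17)-en-19-oate F5, and Ac2O with 4-(dimethylamino)pyridine gives 27.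

**Step 1, the glycidate alkynylation.** BF3 may bind the ester instead of the electron-poor epoxide, giving low conversion or ester attack. The fallback moves the oxidation-state problem to the other end of the C3 unit. It sets out from acetylene 2, bought here as LiC≡CH·H2NCH2CH2NH2, and comes back to the route at aldehyde 7 and alcohol 8. The purchased epoxide (2S)-2-{[(4-methoxyphenyl)methoxy]methyl}oxirane F6 is opened with the acetylide in DMSO at 25 °C to give (2S)-1-[(4-methoxyphenyl)methoxy]pent-4-yn-2-ol F7. Silylation (t-BuMe2SiCl, imidazole) gives tert-butyl({(2S)-1-[(4-methoxyphenyl)methoxy]pent-4-yn-2-yl}oxy)dimethylsilane F8, and DDQ in wet CH2Cl2 gives (2S)-2-[(tert-butyldimethylsilyl)oxy]pent-4-yn-1-ol F9. Swern oxidation then gives aldehyde 7, which is treated in the same flask with 6 to give 8. This costs one extra step.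

**Step 12, the iodo-Wittig olefination.** Yields and Z:E ratios of this reaction on enolisable aldehydes are often modest, and the E-iodide would carry through to the 12E diene. The fallback sets out from aldehyde 29 and comes back at the target 33, bypassing 31. Dibromo-olefination (CBr4, PPh3, Et3N, CH2Cl2, 0 °C) gives methyl (4S,5R,6S,9S,10R)-6-acetoxy-13,13-dibromo-14,15,16-trinorlabda-8(17),12-dien-19-oate F10. A trans-selective Negishi monomethylation (MeZnCl, PdCl2(DPEphos) cat., THF, 0 → 25 °C) exchanges the bromine trans to C11 first and gives methyl (4S,5R,6S,9S,10R,12Z)-6-acetoxy-13-bromo-14,15-dinorlabda-8(17),12-dien-19-oate F11. Stille coupling of F11 with 32 under Pd(t-Bu3P)2, which couples with retention, gives 33.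

## Further compounds

F1 | step 10 | methyl (2RS,6E,8S,10E)-8-[(tert-butyldimethylsilyl)oxy]-12-(1,3-dioxolan-2-yl)-2,6,10-trimethyl-3-oxododeca-6,10-dienoate | O1CCOC1C/C=C(\C)C[C@H](O[Si](C)(C)C(C)(C)C)/C=C(\C)CCC(=O)C(C)C(=O)OC
F2 | step 10 | methyl (4R,5R,6S,9S,10R)-6-[(tert-butyldimethylsilyl)oxy]-12,12-(ethylenedioxy)-3-oxo-13,14,15,16-tetranorlabd-8(17)-en-19-oate | O3CCOC3C[C@H]1C(=C)C[C@H](O[Si](C)(C)C(C)(C)C)[C@@H]2[C@]1(C)CCC(=O)[C@]2(C)C(=O)OC
F3 | step 10 | 3-(4-methylbenzenesulfonyl)hydrazone of F2 | O3CCOC3C[C@H]1C(=C)C[C@H](O[Si](C)(C)C(C)(C)C)[C@@H]2[C@]1(C)CCC(=NNS(=O)(=O)c4ccc(C)cc4)[C@]2(C)C(=O)OC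
F4 | step 10 | methyl (4S,5R,6S,9S,10R)-6-[(tert-butyldimethylsilyl)oxy]-12,12-(ethylenedioxy)-13,14,15,16-tetranorlabd-8(17)-en-19-oate | O3CCOC3C[C@H]1C(=C)C[C@H](O[Si](C)(C)C(C)(C)C)[C@@H]2[C@]1(C)CCC[C@]2(C)C(=O)OC
F5 | step 10 | methyl (4S,5R,6S,9S,10R)-12,12-(ethylenedioxy)-6-hydroxy-13,14,15,16-tetranorlabd-8(17)-en-19-oate | O3CCOC3C[C@H]1C(=C)C[C@H](O)[C@@H]2[C@]1(C)CCC[C@]2(C)C(=O)OC
F6 | step 1 | (2S)-2-{[(4-methoxyphenyl)methoxy]methyl}oxirane | COc1ccc(COC[C@@H]2CO2)cc1
F7 | step 1 | (2S)-1-[(4-methoxyphenyl)methoxy]pent-4-yn-2-ol | C#CC[C@H](O)COCc1ccc(OC)cc1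
F8 | step 1 | tert-butyl({(2S)-1-[(4-methoxyphenyl)methoxy]pent-4-yn-2-yl}oxy)dimethylsilane | C#CC[C@H](O[Si](C)(C)C(C)(C)C)COCc1ccc(OC)cc1
F9 | step 1 | (2S)-2-[(tert-butyldimethylsilyl)oxy]pent-4-yn-1-ol | C#CC[C@H](O[Si](C)(C)C(C)(C)C)CO
F10 | step 12 | methyl (4S,5R,6S,9S,10R)-6-acetoxy-13,13-dibromo-14,15,16-trinorlabda-8(17),12-dien-19-oate | BrC(Br)=CC[C@H]1C(=C)C[C@H](OC(C)=O)[C@@H]2[C@]1(C)CCC[C@]2(C)C(=O)OC
F11 | step 12 | methyl (4S,5R,6S,9S,10R,12Z)-6-acetoxy-13-bromo-14,15-dinorlabda-8(17),12-dien-19-oate | Br/C(C)=C\C[C@H]1C(=C)C[C@H](OC(C)=O)[C@@H]2[C@]1(C)CCC[C@]2(C)C(=O)OC
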